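all flasks: gas phase 1.3 mM (held)

| charge | substrate | remark | time |
|---|---|---|---|
| Sunday's | 13 mM | run made earlier |  |
| Thursday's | 30 mM | run made earlier |  |
| flask | 20 mM |  | 1.5 h |

- Sunday's (time / min: target / %, substrate / %): 4.00: 8.3, 91.4; 10.0: 18.5, 81.2; 25.0: 35.7, 59.2; 50.0: 45.0, 33.3
- Thursday's (time / min: target / %, substrate / %): 4.00: 7.2, 91.8; 10.0: 17.5, 80.6; 25.0: 35.6, 58.6; 50.0: 43.7, 34.5

(scatter of a reading: 0.5 percentage points)

- at the start none of the gas phase is in solution

- autumn: doubling the saturation concentration of gas phase, all else as stated
- noon: doubling the transfer coefficient of the gas phase, all else as stated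

1. amount of target at 1.5 h, in percent of the substrate charged
2. the change that raises the amount of target at 1.5 h, in percent of the substrate charged most ("none" if none brings more than 2 percentage points) (autumn / noon / none)
3. amount of target at 1.5 h, in percent of the substrate charged, after autumn

- The pitfall is to read a growing hole in the balance as a loss that speeds up: Sunday's hole reaches 22 percentage points at 50.0 min, but a loss with a steady constant also grows as target builds up.
- At 50.0 min, substrate stands at 33.3% from 13 mM and 34.5% from 30 mM, so a charge 2.31 times larger falls at about the same pace. We therefore take dissolved gas as steady and freeze it, which makes the making and the loss of target each pseudo-first-order.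
- Sunday's last substrate reading puts the making of target at the start at 0.0220 /min of the charge. Sunday's hole, over a mean target of 30.2%, gives a loss constant of 0.0143 /min.
- The loss ratio, loss constant over making constant (a selectivity factor), is 0.652.
- In this flask by 1.5 h the making rate has slowed to 0.138 of its start, and the earliest target has survived to 0.275 of itself. Their difference, divided by one minus the loss ratio, gives our 39.3%.
- By our reckoning target in this flask peaks near 55.9 min, earlier than 1.5 h, so here faster chemistry costs target. Autumn, doubling both constants, gives us 16.2%. Noon should change little, so we say none.
- The forecast gives 30%, none and 13%, holding that “Target is therefore being lost, in proportion to target, at a rate that grows as gas dissolves.” We agree on the choice, and our two amounts are higher than the forecast's.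

The flask gives 39.4%, none and 16.2%.

    gas phase ⇌ dissolved gas, rate k1*(csat - [dissolved gas]) (kL = 0.270 /s)
    substrate + dissolved gas → target (k = 0.290 /M/s)
    dissolved gas + target → over-reacted product (k = 0.190 /M/s)
    dissolved gas → decomposed reagent (k = 0.00570 /s)

- In this flask dissolved gas refills from the gas phase with a half-time of 2.57 s, against 0.079 h for its use by substrate at 0.669 h. It stands at 1.25 mM after 0.150 h and 1.26 mM at 1.50 h, and here we part from the forecast's growing loss.
- In this flask at 1.50 h, the loss ratio times target is 25.7%, against 14.0% of substrate, so target is past its peak.
- For the neighbour flask stopped at 40 min, the loss ratio reckoning gives 43.0%; computed, it holds 42.5%.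

(Readings and results were computed for an exercise; scatter was added.)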